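**Retrosynthetic overview**
1. Griffinone C (8) ⇒ 2'-hydroxychalcone 7: ring C, the only ring formed, is closed in the last step by a catalyst-controlled 6-endo oxa-Michael addition (the chalcone isomerase reaction), which sets C2 as S directly.
2. 7 ⇒ acetophenone 5 + benzaldehyde 6 (Claisen–Schmidt condensation); rings A and B are bought.
3. 5 ⇒ 4 + carbonate 2 (O-tert-prenylation); 4 ⇒ 3 (aromatic Claisen rearrangement, O-to-C prenyl transfer to C3); 3 ⇒ 1 + 2.
4. Order: ring A decoration (steps 1–3), chalcone (step 4), ring C closure (step 5); no protecting groups.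

Assumption: carbonate 2 is bought as a catalogue reagent; if it is not stocked, it is made in one extra operation from 2-methylbut-3-en-2-ol and Boc2O.

**Step 1**
Reactants: 1 2,4-dihydroxyacetophenone; 2 tert-butyl 2-methylbut-3-en-2-yl carbonate
Product: 3 1-[2-hydroxy-4-(2-methylbut-3-en-2-yloxy)phenyl]ethan-1-one
Conditions: 2 (1.15 equiv), Pd(PPh3)4 (2 mol%), THF, 4 Å MS, 0 °C, 2 h
Reagents that add atoms: tert-butyl 2-methylbut-3-en-2-yl carbonate (2), C=CC(C)(C)OC(=O)OC(C)(C)C
Why: Tsuji–Trost decarboxylative O-allylation: zerovalent palladium ionises the tertiary allylic carbonate, the released tert-butoxide deprotonates the more acidic, non-chelated 4-OH, and the phenoxide attacks the more substituted allyl terminus under kinetic control at 0 °C to give the branched ether, while the chelated 2-OH stays free.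

**Step 2**
Reactants: 3 1-[2-hydroxy-4-(2-methylbut-3-en-2-yloxy)phenyl]ethan-1-one
Product: 4 1-[2,4-dihydroxy-3-(3-methylbut-2-en-1-yl)phenyl]ethan-1-one
Conditions: PhNEt2, 150–160 °C, 2 h, argon
Reagents that add atoms: none
Why: Aromatic Claisen rearrangement ([3,3]-sigmatropic shift): the tertiary allyl aryl ether rearranges readily and the allyl inversion turns the 1,1-dimethylallyl group into a prenyl group at C3, the ortho position favoured by bond fixation in chelated 2-hydroxyacetophenones; the minor C5 isomer is removed by chromatography.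

**Step 3**
Reactants: 4 1-[2,4-dihydroxy-3-(3-methylbut-2-en-1-yl)phenyl]ethan-1-one; 2 tert-butyl 2-methylbut-3-en-2-yl carbonate
Product: 5 1-[2-hydroxy-3-(3-methylbut-2-en-1-yl)-4-(2-methylbut-3-en-2-yloxy)phenyl]ethan-1-one
Conditions: 2 (1.3 equiv), Pd(PPh3)4 (3 mol%), THF, 4 Å MS, 0 °C, 3 h; Et3N-washed silica
Reagents that add atoms: tert-butyl 2-methylbut-3-en-2-yl carbonate (2), C=CC(C)(C)OC(=O)OC(C)(C)C
Why: Second Tsuji–Trost O-tert-prenylation: only the 4-OH is available (the 2-OH is chelated to the acetyl group), and low temperature with a short reaction time keeps the kinetic branched ether from isomerising to the linear prenyl ether.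

**Step 4**
Reactants: 5 1-[2-hydroxy-3-(3-methylbut-2-en-1-yl)-4-(2-methylbut-3-en-2-yloxy)phenyl]ethan-1-one; 6 benzaldehyde
Product: 7 (E)-1-[2-hydroxy-3-(3-methylbut-2-en-1-yl)-4-(2-methylbut-3-en-2-yloxy)phenyl]-3-phenylprop-2-en-1-one
Conditions: 6 (1.2 equiv), KOH (3 equiv), EtOH, 0 °C to rt, 24 h; aq NH4Cl quench at 0 °C; chromatography below 40 °C
Reagents that add atoms: benzaldehyde (6), O=Cc1ccccc1
Why: Claisen–Schmidt condensation (crossed aldol, then E1cB dehydration) gives the E-enone; in strong base the product stays open as its phenoxide, the allyl ether and prenyl group are base-stable, and the buffered quench spares the acid-labile tertiary allyl aryl ether (any trace of racemic flavanone is removed at this stage).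

**Step 5**
Reactants: 7 (E)-1-[2-hydroxy-3-(3-methylbut-2-en-1-yl)-4-(2-methylbut-3-en-2-yloxy)phenyl]-3-phenylprop-2-en-1-one
Product: 8 Griffinone C, (2S)-8-(3-methylbut-2-en-1-yl)-7-(2-methylbut-3-en-2-yloxy)-2-phenyl-2,3-dihydro-4H-chromen-4-one
Conditions: squaramide from 9-amino-9-deoxy-epi-quinidine and 3,5-bis(trifluoromethyl)aniline (10 mol%), toluene (0.1 M), 4 Å MS, 0 °C to rt, stopped at about 70% conversion (chiral HPLC); recovered 7 recycled
Reagents that add atoms: none
Why: Proposed new method: enantioselective 6-endo-trig intramolecular oxa-Michael addition by a small-molecule chalcone isomerase mimic. The quinuclidine nitrogen takes the phenolic proton as a general base while the two squaramide N–H bonds bind the ketone oxygen; together they replace the intramolecular OH···O=C hydrogen bond that holds 7 in its unreactive rotamer. The phenoxide oxygen then attacks one face of the β-carbon inside the chiral pocket, the squaramide stabilises the developing enolate like an oxyanion hole, and the quinuclidinium protonates C3. C2 is the only stereocentre and is set here under kinetic control, so the reaction is stopped before the retro-oxa-Michael equilibrium can erode ee. The facial sense cannot be predicted with certainty for this substrate; if the first analytical run shows 2R, the pseudoenantiomeric quinine-derived squaramide is used instead. The ortho-prenyl group twists the bulky tertiary ether out of conjugation, which keeps the enone electrophilic. Closest known reaction types: cinchona thiourea-catalysed oxa-Michael cyclisation of ester-activated 2'-hydroxychalcones to flavanones, quinine-catalysed cyclisation of o-hydroxyaryl enones to 2-substituted chromanones, and chiral ammonium ion-pair cyclisation of 2'-hydroxychalcone itself.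

**Compound list**
1 | 2,4-dihydroxyacetophenone | CC(=O)c1ccc(O)cc1O | starting material
2 | tert-butyl 2-methylbut-3-en-2-yl carbonate | C=CC(C)(C)OC(=O)OC(C)(C)C | starting material
3 | 1-[2-hydroxy-4-(2-methylbut-3-en-2-yloxy)phenyl]ethan-1-one | CC(=O)c1ccc(OC(C)(C)C=C)cc1O | intermediate
4 | 1-[2,4-dihydroxy-3-(3-methylbut-2-en-1-yl)phenyl]ethan-1-one | CC(=O)c1ccc(O)c(CC=C(C)C)c1O | intermediate
5 | 1-[2-hydroxy-3-(3-methylbut-2-en-1-yl)-4-(2-methylbut-3-en-2-yloxy)phenyl]ethan-1-one | CC(=O)c1ccc(OC(C)(C)C=C)c(CC=C(C)C)c1O | intermediate
6 | benzaldehyde | O=Cc1ccccc1 | starting material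
7 | (E)-1-[2-hydroxy-3-(3-methylbut-2-en-1-yl)-4-(2-methylbut-3-en-2-yloxy)phenyl]-3-phenylprop-2-en-1-one | O=C(/C=C/c1ccccc1)c1ccc(OC(C)(C)C=C)c(CC=C(C)C)c1O | intermediate
8 | Griffinone C, (2S)-8-(3-methylbut-2-en-1-yl)-7-(2-methylbut-3-en-2-yloxy)-2-phenyl-2,3-dihydro-4H-chromen-4-one | C=CC(C)(C)Oc1ccc2c(c1CC=C(C)C)O[C@H](c1ccccc1)CC2=O | target

**Totals**
Total step count: 5. Longest linear sequence: 5 (1 → 3 → 4 → 5 → 7 → 8).

**Steps most likely to fail, with fallbacks**

Step 5 (asymmetric ring closure) is the main risk. The enone is not activated, the reaction is reversible, and both ee and conversion could be low. Compounds 5, 7 and 8 must also stay below about 100 °C and away from acid, because the tertiary allyl ether can undergo a second Claisen shift or ionise. The product configuration is checked by chiral HPLC and circular dichroism (2S-flavanones show a positive Cotton effect near 330 nm and a negative one near 290 nm). The fallback sets out from 7 and returns at 8. Chalcone 7 is cyclised without stereocontrol (NaOAc, EtOH, 78 °C, equilibrium mixture, chalcone recycled) to racemic 8-(3-methylbut-2-en-1-yl)-7-(2-methylbut-3-en-2-yloxy)-2-phenyl-2,3-dihydro-4H-chromen-4-one F1. Preparative chiral SFC on an amylose tris(3,5-dimethylphenylcarbamate) phase then gives 8 and the unwanted (2R)-8-(3-methylbut-2-en-1-yl)-7-(2-methylbut-3-en-2-yloxy)-2-phenyl-2,3-dihydro-4H-chromen-4-one F2. F2 is re-equilibrated through the chalcone under the same NaOAc conditions and resolved again, so the material is not lost.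

Step 3 (second O-tert-prenylation) may fail because the 4-OH of 4 is flanked by the prenyl group. Slow alkylation or drift to the linear prenyl ether is possible. The fallback sets out from 4 and returns at 5. Phenol 4 is alkylated with 3-chloro-3-methylbut-1-yne (K2CO3, KI, catalytic CuI, acetone, 55 °C) to 1-[2-hydroxy-3-(3-methylbut-2-en-1-yl)-4-(2-methylbut-3-yn-2-yloxy)phenyl]ethan-1-one F3. The terminal alkyne is then semi-hydrogenated (H2 at 1 atm, Pd on CaCO3 poisoned with Pb(OAc)2, quinoline, EtOAc, rt) to 5; the trisubstituted prenyl alkene and the aryl ketone are untouched.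

Step 2 (Claisen rearrangement) may give too much of the C5 isomer, or the ortho-prenylphenol may cyclise to a chroman on prolonged heating. The fallback sets out from 1 and returns at 4, replacing steps 1 and 2. The dianion of 1 is C-prenylated directly with 1-bromo-3-methylbut-2-ene in 10% aqueous KOH at 0 °C to rt. This gives 4 in modest yield after chromatographic removal of the O-prenyl and C5-prenyl isomers, and passes through no new compound (F0).

**Further compounds**
F1 | step 5 | racemic 8-(3-methylbut-2-en-1-yl)-7-(2-methylbut-3-en-2-yloxy)-2-phenyl-2,3-dihydro-4H-chromen-4-one | C=CC(C)(C)Oc1ccc2c(c1CC=C(C)C)OC(c1ccccc1)CC2=O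
F2 | step 5 | (2R)-8-(3-methylbut-2-en-1-yl)-7-(2-methylbut-3-en-2-yloxy)-2-phenyl-2,3-dihydro-4H-chromen-4-one | C=CC(C)(C)Oc1ccc2c(c1CC=C(C)C)O[C@@H](c1ccccc1)CC2=O
F3 | step 3 | 1-[2-hydroxy-3-(3-methylbut-2-en-1-yl)-4-(2-methylbut-3-yn-2-yloxy)phenyl]ethan-1-one | CC(=O)c1ccc(OC(C)(C)C#C)c(CC=C(C)C)c1O
F0 | step 2 | none | none
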